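**Retrosynthetic overview**

1. Feature: in the 2-aryl-3-(hydroxymethyl)-2,3-dihydrobenzofuran, C3, C3a and the exocyclic CH2OH carbon are C3, C4a and C4 of a 2-arylchroman-4-one, so ring O1–C2–C3–C3a–C7a is the one-carbon-contracted pyranone ring of a flavanone.
2. Target ⇒ desilylation, Wittig formyl-olefination and oxidation ⇒ C5 aryl ester carrying two protected erythro β-O-4 units, added inner unit first; each unit: C8–O by phenol alkylation with a bromoacetyl oxazolidinone, C7–C8 by Evans syn-aldol (threo), C7 inverted by Mitsunobu.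
3. Dihydrobenzofuran diester 17 ⇒ 3-diazoflavanone 14 (photochemical Wolff contraction, C4a migrates from C4 to C3) ⇒ (R)-flavanone 11 ⇒ chromone 6 + arylboronic acid 10 (asymmetric palladium conjugate addition).
4. Ring order: pyranone ring of the chromone (enaminone cyclisation), then its contraction to the dihydrofuran ring in the key step; no other ring is formed.

Key step: step 8

Remark: erythro in the target is (7R,8S), i.e. C7–OH and C8–OAr anti in the extended chain; a syn-selective aldol therefore gives the threo (7S,8S) series and C7 is inverted afterwards.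
Remark: (S)-t-BuPyOx is assumed to give the 2R flavanone, by analogy with its sense of induction on cyclic enones; the ligand antipode would be used if the sense proves opposite.

Abbreviations in names: Xc = (R)-4-benzyl-2-oxooxazolidin-3-yl; DBF–O = 2,6-dimethoxy-4-[(2R,3S)-3-(tert-butyldimethylsilyloxymethyl)-7-methoxy-5-(methoxycarbonyl)-2,3-dihydrobenzofuran-2-yl]phenoxy; C7/C8/C9 = benzylic carbinol, aryloxy-bearing and CH2O carbons of a β-O-4 unit.

**Route**

Step 1
Reactants: 1 methyl vanillate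
Product: 2 methyl 4-hydroxy-3-iodo-5-methoxybenzoate
Conditions: N-iodosuccinimide, TsOH·H2O (10 mol%), MeCN, rt
Reagents that add atoms: N-iodosuccinimide, O=C1CCC(=O)N1I
Why: Electrophilic aromatic iodination goes to the only free position ortho to the phenol, since the para position carries the ester and the other ortho position the methoxy group.

Step 2
Reactants: 2 methyl 4-hydroxy-3-iodo-5-methoxybenzoate
Product: 4 methyl 3-acetyl-4-hydroxy-5-methoxybenzoate, via enol ether 3 (not isolated)
Conditions: tributyl(1-ethoxyvinyl)stannane, PdCl2(PPh3)2 (5 mol%), dioxane, 100 °C; then 2 M HCl, THF, rt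
Reagents that add atoms: tributyl(1-ethoxyvinyl)stannane, CCCC[Sn](CCCC)(CCCC)C(=C)OCC; water, O
Why: Stille coupling of the aryl iodide with an acetyl-anion equivalent tolerates the phenol and the ester, and acid hydrolysis of the enol ether unmasks the methyl ketone.

Step 3
Reactants: 4 methyl 3-acetyl-4-hydroxy-5-methoxybenzoate
Product: 6 methyl 8-methoxy-4-oxo-4H-chromene-6-carboxylate, via enaminone 5 (not isolated)
Conditions: Me2NCH(OMe)2, toluene, 90 °C; concentrate; then conc. HCl, CH2Cl2, rt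
Reagents that add atoms: N,N-dimethylformamide dimethyl acetal, COC(OC)N(C)C
Why: Condensation of the acetyl group with the formamide acetal gives the enaminone, and acid-promoted addition of the phenol with loss of dimethylamine closes the pyranone ring (enaminone chromone synthesis).

Step 4
Reactants: 7 4-bromo-2,6-dimethoxyphenol
Product: 8 2-(benzyloxy)-5-bromo-1,3-dimethoxybenzene
Conditions: BnBr, K2CO3, DMF, 60 °C
Reagents that add atoms: benzyl bromide, BrCc1ccccc1
Why: Williamson etherification protects the phenol as a benzyl ether that survives the organolithium, enolate and photochemical steps and is removed later by hydrogenolysis.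

Step 5
Reactants: 8 2-(benzyloxy)-5-bromo-1,3-dimethoxybenzene
Product: 10 (4-benzyloxy-3,5-dimethoxyphenyl)boronic acid, via aryllithium 9 (not isolated)
Conditions: n-BuLi, THF, −78 °C; B(Oi-Pr)3, −78 °C to rt; 1 M HCl
Reagents that add atoms: triisopropyl borate, CC(C)OB(OC(C)C)OC(C)C; water, O
Why: Bromine–lithium exchange, borylation and hydrolysis is the standard route to an electron-rich arylboronic acid.

Step 6
Reactants: 6 methyl 8-methoxy-4-oxo-4H-chromene-6-carboxylate; 10 (4-benzyloxy-3,5-dimethoxyphenyl)boronic acid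
Product: 11 methyl (2R)-2-(4-benzyloxy-3,5-dimethoxyphenyl)-8-methoxy-4-oxochromane-6-carboxylate
Conditions: Pd(OCOCF3)2 (5 mol%), (S)-4-tert-butyl-2-(pyridin-2-yl)-4,5-dihydrooxazole (6 mol%), NH4PF6 (30 mol%), H2O (5 equiv), ClCH2CH2Cl, 60 °C
Reagents that add atoms: none
Why: Enantioselective conjugate addition of the arylboronic acid to the chromone under cationic divalent palladium–pyridine-oxazoline catalysis sets C2 by ligand-controlled face selection in the aryl–palladium insertion, and water protonates the palladium enolate to release the flavanone.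

Step 7
Reactants: 11 (2R)-flavanone
Product: 14 methyl (2S)-2-(4-benzyloxy-3,5-dimethoxyphenyl)-3-diazo-8-methoxy-4-oxochromane-6-carboxylate (C2 spatially as in 11), via lithium enolate 12 (not isolated), via trifluoroacetyl ketone 13 (not isolated)
Conditions: LiN(SiMe3)2, THF, −78 °C; CF3CO2CH2CF3, −78 °C, 10 min; 5% HCl quench; then MsN3, Et3N, H2O (1 equiv), MeCN, 0 °C
Reagents that add atoms: methanesulfonyl azide, CS(=O)(=O)N=[N+]=[N-]
Why: Detrifluoroacetylative diazo transfer activates the ketone as its trifluoroacetyl derivative at −78 °C, where retro-oxa-Michael opening of the enolate is slow, and the sulfonyl azide then delivers N2 to C3 with loss of the trifluoroacetyl group, so C2 is not touched (its descriptor changes only through the priority change at C3).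

Step 8
Reactants: 14 3-diazoflavanone
Product: 17 dimethyl (2R,3R)-trans-2-(4-benzyloxy-3,5-dimethoxyphenyl)-7-methoxy-2,3-dihydrobenzofuran-3,5-dicarboxylate, via ketene 15 (not isolated), via cis diester 16 (not isolated)
Conditions: hν (365 nm), degassed MeOH, 0 °C; then NaOMe (0.2 equiv), MeOH, 0 °C to rt
Reagents that add atoms: methanol, CO
Why: Photoexcitation of the s-cis-locked α-diazo ketone expels N2 with concerted 1,2-shift of aryl carbon C4a from the carbonyl carbon C4 to C3 (Wolff rearrangement), giving ketene 15 in which the new C3–C3a bond closes ring O1–C2–C3–C3a–C7a and former C4 is exocyclic; methanol then adds to the ketene to give the methyl ester. The closest known reaction type is the photochemical Wolff ring contraction of cyclic 2-diazo-1-aryl ketones, such as 2-diazo-1-tetralones and 3-diazochroman-4-ones, to indane- and 2,3-dihydrobenzofuran-carboxylates. The dihydrofuran ring is thus closed by ring contraction through 1,2-aryl migration, not by a cyclisation onto oxygen or carbon. C3 is the new stereocentre: ketonisation of the ketene-derived enol is expected to favour the cis epimer 16 (protonation anti to the C2 aryl group), and catalytic NaOMe equilibrates C3 through the ester enolate to the thermodynamically preferred trans arrangement dictated by the C2 aryl group, while C2 itself is a spectator. The step needs aryl migration to outrun 1,2-hydride shift from C2 (which would give the flavone) and O–H insertion of a free carbene into methanol; the rigid s-cis geometry of the cyclic diazo ketone, direct irradiation without sensitiser or metal catalyst and low temperature favour the concerted pathway.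

Step 9
Reactants: 17 trans diester
Product: 18 methyl (2R,3S)-2-(4-benzyloxy-3,5-dimethoxyphenyl)-3-(hydroxymethyl)-7-methoxy-2,3-dihydrobenzofuran-5-carboxylate
Conditions: LiBH4 (1.1 equiv), THF, 0 °C
Reagents that add atoms: none
Why: Chemoselective hydride reduction, because the aliphatic ester activated by its α-aryl and β-oxygen substituents is reduced much faster than the conjugated benzoate deactivated by the para ring oxygen, which is kept as the latent C5 aldehyde.

Step 10
Reactants: 18 hydroxymethyl ester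
Product: 19 TBS ether of 18 (C3–CH2OTBS)
Conditions: TBSCl, imidazole, DMF, rt
Reagents that add atoms: tert-butyldimethylsilyl chloride, CC(C)(C)[Si](C)(C)Cl
Why: Silylation of the primary alcohol gives a group stable to hydrogenolysis, boron enolates, borohydride, Mitsunobu and i-Bu2AlH conditions and removable by fluoride at the end.

Step 11
Reactants: 19 TBS ether
Product: 20 phenol (4-hydroxy-3,5-dimethoxyphenyl at C2; DBF–OH)
Conditions: H2 (1 atm), 10% Pd/C, EtOAc, rt
Reagents that add atoms: none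
Why: Hydrogenolysis cleaves the primary aryl benzyl ether much faster than the hindered cyclic benzylic C2–O bond of the dihydrobenzofuran, and the silyl ether and ester are inert.

Step 12
Reactants: 21 (R)-4-benzyloxazolidin-2-one
Product: 23 (R)-4-benzyl-3-(bromoacetyl)oxazolidin-2-one, via N-lithio oxazolidinone 22 (not isolated)
Conditions: n-BuLi, THF, −78 °C; BrCH2COBr, −78 °C
Reagents that add atoms: bromoacetyl bromide, BrCC(Br)=O
Why: N-acylation of the lithiated oxazolidinone with the acid bromide is the standard preparation of an α-halo imide.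

Step 13
Reactants: 20 phenol; 23 bromoacetyl imide
Product: 24 aryloxyacetyl imide Xc–CO–CH2–O–DBF
Conditions: K2CO3, MeCN, rt
Reagents that add atoms: none
Why: SN2 O-alkylation of the phenoxide by the activated α-bromo imide (Williamson etherification) forms the C8–O bond of the inner β-O-4 unit and installs the auxiliary in one operation.

Step 14
Reactants: 25 syringaldehyde
Product: 26 4-benzyloxy-3,5-dimethoxybenzaldehyde
Conditions: BnBr, K2CO3, DMF, 60 °C
Reagents that add atoms: benzyl bromide, BrCc1ccccc1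
Why: Williamson etherification masks the phenol of the acceptor aldehyde so that it can be released by hydrogenolysis after the aldol.

Step 15
Reactants: 24 aryloxyacetyl imide; 26 4-benzyloxy-3,5-dimethoxybenzaldehyde
Product: 28 syn aldol adduct Xc–CO–CH(O–DBF)–CH(OH)–Ar with (2R,3S) configuration (Ar = 4-benzyloxy-3,5-dimethoxyphenyl), via boron enolate 27 (not isolated)
Conditions: Bu2BOTf, i-Pr2NEt, CH2Cl2, −78 to 0 °C; 26, −78 to 0 °C; then pH 7 buffer, MeOH, 30% H2O2, 0 °C
Reagents that add atoms: none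
Why: Evans syn-aldol, in which the Z boron enolate reacts through a chair Zimmerman–Traxler transition state on the face away from the benzyl group of the (R)-auxiliary, sets C8 (S in the later diol) and C7 in the syn, that is threo, relationship.

Step 16
Reactants: 28 syn aldol adduct
Product: 29 threo diol (1S,2S)-1-(4-benzyloxy-3,5-dimethoxyphenyl)-2-(DBF–O)propane-1,3-diol
Conditions: NaBH4, THF/H2O (4:1), 0 °C to rt
Reagents that add atoms: none
Why: Borohydride reduces the activated exocyclic imide carbonyl to the C9 primary alcohol and releases the auxiliary, while the conjugated aryl methyl ester and the silyl ether are inert and no stereocentre is affected.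

Step 17
Reactants: 29 threo diol
Product: 30 C9 mono-TBS ether of 29 (C7–OH free)
Conditions: TBSCl (1.05 equiv), imidazole, CH2Cl2, 0 °C
Reagents that add atoms: tert-butyldimethylsilyl chloride, CC(C)(C)[Si](C)(C)Cl
Why: The primary hydroxyl is silylated much faster than the hindered secondary benzylic one, which stays free for the later inversion.

Step 18
Reactants: 30 mono-TBS ether
Product: 31 phenol (debenzylated 30)
Conditions: H2 (1 atm), 10% Pd/C, EtOAc, rt
Reagents that add atoms: none
Why: Hydrogenolysis of the aryl benzyl ether under neutral conditions leaves the free benzylic alcohol and the cyclic benzylic ether intact, and is placed before the Mitsunobu step so that no benzylic ester is exposed to hydrogen.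

Step 19
Reactants: 31 phenol; 23 bromoacetyl imide
Product: 32 aryloxyacetyl imide of 31 (ArO–CH2–CO–Xc; inner unit threo with free C7–OH)
Conditions: K2CO3, MeCN, rt
Reagents that add atoms: none
Why: The phenoxide is alkylated selectively in the presence of the far less acidic secondary alcohol (Williamson etherification), forming the C8–O bond of the outer unit.

Step 20
Reactants: 32 threo alcohol imide
Product: 33 erythro (7R,8S) C7 benzoate of 32
Conditions: PPh3, i-PrO2CN=NCO2i-Pr, PhCO2H, toluene, −20 °C to rt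
Reagents that add atoms: benzoic acid, OC(=O)c1ccccc1
Why: Mitsunobu esterification displaces the activated benzylic oxygen by benzoate with inversion (SN2), turning the threo (7S,8S) unit into the erythro (7R,8S) unit and protecting C7–O as an ester without α-hydrogens for the next aldol.

Step 21
Reactants: 34 vanillin
Product: 35 3-methoxy-4-(triisopropylsilyloxy)benzaldehyde
Conditions: i-Pr3SiCl, imidazole, DMF, rt
Reagents that add atoms: triisopropylsilyl chloride, CC(C)[Si](Cl)(C(C)C)C(C)C
Why: Silylation gives a robust aryl silyl ether that survives the remaining steps and is cleaved by fluoride in the presence of the enal.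

Step 22
Reactants: 33 benzoate imide; 35 silyl-protected vanillin
Product: 37 syn aldol adduct of 33 with 35 (new unit (2R,3S) in the acyl chain), via boron enolate 36 (not isolated)
Conditions: Bu2BOTf, i-Pr2NEt, CH2Cl2, −78 to 0 °C; 35, −78 to 0 °C; then pH 7 buffer, MeOH, 30% H2O2, 0 °C
Reagents that add atoms: none
Why: A second Evans syn-aldol, controlled by the auxiliary through the chair transition state of the Z boron enolate and independent of the remote stereocentres, sets C8 and C7 of the outer unit in the threo relationship.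

Step 23
Reactants: 37 syn aldol adduct
Product: 38 outer threo (7S,8S) diol
Conditions: NaBH4, THF/H2O (4:1), 0 °C
Reagents that add atoms: none
Why: Borohydride cleaves the imide reductively to the C9 alcohol while the benzoate, the aryl methyl ester and the silyl ethers are inert at this temperature.

Step 24
Reactants: 38 outer threo diol
Product: 39 C9 mono-TBS ether of 38
Conditions: TBSCl (1.05 equiv), imidazole, CH2Cl2, 0 °C
Reagents that add atoms: tert-butyldimethylsilyl chloride, CC(C)(C)[Si](C)(C)Cl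
Why: Selective silylation of the primary hydroxyl leaves only the secondary benzylic alcohol free.

Step 25
Reactants: 39 threo alcohol
Product: 40 bis-benzoate with both units erythro (7R,8S)
Conditions: PPh3, i-PrO2CN=NCO2i-Pr, PhCO2H, toluene, −20 °C to rt
Reagents that add atoms: benzoic acid, OC(=O)c1ccccc1
Why: Mitsunobu inversion at the outer benzylic carbon gives the second erythro unit by SN2 displacement with benzoate.

Step 26
Reactants: 40 bis-benzoate methyl ester
Product: 41 triol (C5–CH2OH and both C7–OH free)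
Conditions: i-Bu2AlH (8 equiv), CH2Cl2, −78 to 0 °C; aq. KNaC4H4O6
Reagents that add atoms: none
Why: The aluminium hydride reduces the aryl methyl ester to the benzylic alcohol and cleaves both benzoates reductively without touching silyl ethers or any stereocentre.

Step 27
Reactants: 41 triol
Product: 42 C5 aldehyde
Conditions: [Cu(MeCN)4]OTf (5 mol%), 2,2'-bipyridine (5 mol%), TEMPO (5 mol%), N-methylimidazole (10 mol%), MeCN/CH2Cl2, air, rt
Reagents that add atoms: none
Why: Aerobic copper/TEMPO oxidation is selective for the unhindered primary benzylic alcohol, the two hindered secondary benzylic alcohols being poor substrates for the TEMPO-based catalyst.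

Step 28
Reactants: 42 C5 aldehyde
Product: 43 (E)-enal
Conditions: Ph3P=CHCHO (1.3 equiv), toluene, 80 °C
Reagents that add atoms: (triphenylphosphoranylidene)acetaldehyde, O=CC=P(c1ccccc1)(c1ccccc1)c1ccccc1
Why: Wittig olefination of the aryl aldehyde with the stabilised formyl ylide gives the E-configured cinnamaldehyde and tolerates the free secondary alcohols.

Step 29
Reactants: 43 silyl-protected enal
Product: 44 target CNP0192639.1
Conditions: Bu4NF (8 equiv), AcOH (8 equiv), THF, 0 °C to rt
Reagents that add atoms: none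
Why: Fluoride cleaves the three primary TBS ethers and the aryl triisopropylsilyl ether, and acetic acid buffering protects the enal and the phenolic β-O-4 unit from base.

**Compound list**

1 | methyl vanillate | COC(=O)c1ccc(O)c(OC)c1 | starting material
2 | methyl 4-hydroxy-3-iodo-5-methoxybenzoate | COC(=O)c1cc(I)c(O)c(OC)c1 | intermediate
3 | methyl 3-(1-ethoxyvinyl)-4-hydroxy-5-methoxybenzoate (not isolated) | CCOC(=C)c1cc(C(=O)OC)cc(OC)c1O | intermediate
4 | methyl 3-acetyl-4-hydroxy-5-methoxybenzoate | CC(=O)c1cc(C(=O)OC)cc(OC)c1O | intermediate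
5 | methyl 3-[(E)-3-(dimethylamino)acryloyl]-4-hydroxy-5-methoxybenzoate (not isolated) | CN(C)/C=C/C(=O)c1cc(C(=O)OC)cc(OC)c1O | intermediate
6 | methyl 8-methoxy-4-oxo-4H-chromene-6-carboxylate | COC(=O)c1cc(OC)c2occc(=O)c2c1 | intermediate
7 | 4-bromo-2,6-dimethoxyphenol | COc1cc(Br)cc(OC)c1O | starting material
8 | 2-(benzyloxy)-5-bromo-1,3-dimethoxybenzene | COc1cc(Br)cc(OC)c1OCc1ccccc1 | intermediate
9 | (4-benzyloxy-3,5-dimethoxyphenyl)lithium (not isolated) | [Li]c1cc(OC)c(OCc2ccccc2)c(OC)c1 | intermediate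
10 | (4-benzyloxy-3,5-dimethoxyphenyl)boronic acid | OB(O)c1cc(OC)c(OCc2ccccc2)c(OC)c1 | intermediate
11 | methyl (2R)-2-(4-benzyloxy-3,5-dimethoxyphenyl)-8-methoxy-4-oxochromane-6-carboxylate | COc1cc([C@@H]2Oc3c(OC)cc(C(=O)OC)cc3C(=O)C2)cc(OC)c1OCc1ccccc1 | intermediate
12 | lithium enolate of 11 (C3=C4–OLi, C2 unchanged; not isolated) | COc1cc([C@@H]2Oc3c(OC)cc(C(=O)OC)cc3C(O[Li])=C2)cc(OC)c1OCc1ccccc1 | intermediate
13 | 3-trifluoroacetyl derivative of 11 (C3 enolisable, C2 unchanged; not isolated) | COc1cc([C@@H]2Oc3c(OC)cc(C(=O)OC)cc3C(=O)C2C(=O)C(F)(F)F)cc(OC)c1OCc1ccccc1 | intermediate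
14 | methyl (2S)-2-(4-benzyloxy-3,5-dimethoxyphenyl)-3-diazo-8-methoxy-4-oxochromane-6-carboxylate | COc1cc([C@@H]2Oc3c(OC)cc(C(=O)OC)cc3C(=O)C2=[N+]=[N-])cc(OC)c1OCc1ccccc1 | intermediate
15 | methyl 2-(4-benzyloxy-3,5-dimethoxyphenyl)-7-methoxy-3-(oxomethylidene)-2,3-dihydrobenzofuran-5-carboxylate, ketene, C2 unchanged (not isolated) | COc1cc([C@@H]2Oc3c(OC)cc(C(=O)OC)cc3C2=C=O)cc(OC)c1OCc1ccccc1 | intermediate
16 | dimethyl (2R,3S)-cis-2-(4-benzyloxy-3,5-dimethoxyphenyl)-7-methoxy-2,3-dihydrobenzofuran-3,5-dicarboxylate (not isolated) | COc1cc([C@@H]2Oc3c(OC)cc(C(=O)OC)cc3[C@@H]2C(=O)OC)cc(OC)c1OCc1ccccc1 | intermediate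
17 | dimethyl (2R,3R)-trans-2-(4-benzyloxy-3,5-dimethoxyphenyl)-7-methoxy-2,3-dihydrobenzofuran-3,5-dicarboxylate | COc1cc([C@@H]2Oc3c(OC)cc(C(=O)OC)cc3[C@H]2C(=O)OC)cc(OC)c1OCc1ccccc1 | intermediate
18 | methyl (2R,3S)-2-(4-benzyloxy-3,5-dimethoxyphenyl)-3-(hydroxymethyl)-7-methoxy-2,3-dihydrobenzofuran-5-carboxylate | COc1cc([C@@H]2Oc3c(OC)cc(C(=O)OC)cc3[C@H]2CO)cc(OC)c1OCc1ccccc1 | intermediate
19 | TBS ether of 18 | COc1cc([C@@H]2Oc3c(OC)cc(C(=O)OC)cc3[C@H]2CO[Si](C)(C)C(C)(C)C)cc(OC)c1OCc1ccccc1 | intermediate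
20 | methyl (2R,3S)-3-(tert-butyldimethylsilyloxymethyl)-2-(4-hydroxy-3,5-dimethoxyphenyl)-7-methoxy-2,3-dihydrobenzofuran-5-carboxylate (DBF–OH) | COc1cc([C@@H]2Oc3c(OC)cc(C(=O)OC)cc3[C@H]2CO[Si](C)(C)C(C)(C)C)cc(OC)c1O | intermediate
21 | (R)-4-benzyloxazolidin-2-one | O=C1N[C@H](Cc2ccccc2)CO1 | starting material
22 | N-lithio-(R)-4-benzyloxazolidin-2-one (not isolated) | [Li]N1[C@H](Cc2ccccc2)COC1=O | intermediate
23 | (R)-4-benzyl-3-(bromoacetyl)oxazolidin-2-one | BrCC(=O)N1[C@H](Cc2ccccc2)COC1=O | intermediate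
24 | Xc–CO–CH2–O–DBF, aryloxyacetyl imide of 20 | O=C(COc1c(OC)cc([C@@H]2Oc3c(OC)cc(C(=O)OC)cc3[C@H]2CO[Si](C)(C)C(C)(C)C)cc1OC)N4[C@H](Cc5ccccc5)COC4=O | intermediate
25 | syringaldehyde | COc1cc(C=O)cc(OC)c1O | starting material
26 | 4-benzyloxy-3,5-dimethoxybenzaldehyde | COc1cc(C=O)cc(OC)c1OCc1ccccc1 | intermediate
27 | Z dibutylboron enolate of 24 (not isolated) | CCCCB(CCCC)O/C(N4[C@H](Cc5ccccc5)COC4=O)=C\Oc1c(OC)cc([C@@H]2Oc3c(OC)cc(C(=O)OC)cc3[C@H]2CO[Si](C)(C)C(C)(C)C)cc1OC | intermediate
28 | syn aldol adduct, Xc–CO–(2R)-CH(O–DBF)–(3S)-CH(OH)–(4-benzyloxy-3,5-dimethoxyphenyl) | COc1cc([C@H](O)[C@H](C(=O)N4[C@H](Cc5ccccc5)COC4=O)Oc2c(OC)cc([C@@H]6Oc7c(OC)cc(C(=O)OC)cc7[C@H]6CO[Si](C)(C)C(C)(C)C)cc2OC)cc(OC)c1OCc8ccccc8 | intermediate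
29 | threo diol, (1S,2S)-1-(4-benzyloxy-3,5-dimethoxyphenyl)-2-(DBF–O)propane-1,3-diol | COc1cc([C@H](O)[C@H](CO)Oc2c(OC)cc([C@@H]6Oc7c(OC)cc(C(=O)OC)cc7[C@H]6CO[Si](C)(C)C(C)(C)C)cc2OC)cc(OC)c1OCc8ccccc8 | intermediate
30 | 3-O-TBS ether of 29 (C7–OH free, threo) | COc1cc([C@H](O)[C@H](CO[Si](C)(C)C(C)(C)C)Oc2c(OC)cc([C@@H]6Oc7c(OC)cc(C(=O)OC)cc7[C@H]6CO[Si](C)(C)C(C)(C)C)cc2OC)cc(OC)c1OCc8ccccc8 | intermediate
31 | phenol from 30 (4-hydroxy-3,5-dimethoxyphenyl carbinol, threo) | COc1cc([C@H](O)[C@H](CO[Si](C)(C)C(C)(C)C)Oc2c(OC)cc([C@@H]6Oc7c(OC)cc(C(=O)OC)cc7[C@H]6CO[Si](C)(C)C(C)(C)C)cc2OC)cc(OC)c1O | intermediate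
32 | 31 O-alkylated at the phenol with CH2–CO–Xc (inner unit threo 7S,8S, C7–OH free) | COc1cc([C@H](O)[C@H](CO[Si](C)(C)C(C)(C)C)Oc2c(OC)cc([C@@H]6Oc7c(OC)cc(C(=O)OC)cc7[C@H]6CO[Si](C)(C)C(C)(C)C)cc2OC)cc(OC)c1OCC(=O)N4[C@H](Cc5ccccc5)COC4=O | intermediate
33 | C7 benzoate of inverted 32 (inner unit erythro 7R,8S) | COc1cc([C@@H](OC(=O)c9ccccc9)[C@H](CO[Si](C)(C)C(C)(C)C)Oc2c(OC)cc([C@@H]6Oc7c(OC)cc(C(=O)OC)cc7[C@H]6CO[Si](C)(C)C(C)(C)C)cc2OC)cc(OC)c1OCC(=O)N4[C@H](Cc5ccccc5)COC4=O | intermediate
34 | vanillin | COc1cc(C=O)ccc1O | starting material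
35 | 3-methoxy-4-(triisopropylsilyloxy)benzaldehyde | COc1cc(C=O)ccc1O[Si](C(C)C)(C(C)C)C(C)C | intermediate
36 | Z dibutylboron enolate of 33 (not isolated) | CCCCB(CCCC)O/C(N4[C@H](Cc5ccccc5)COC4=O)=C\Oc1c(OC)cc([C@@H](OC(=O)c9ccccc9)[C@H](CO[Si](C)(C)C(C)(C)C)Oc2c(OC)cc([C@@H]6Oc7c(OC)cc(C(=O)OC)cc7[C@H]6CO[Si](C)(C)C(C)(C)C)cc2OC)cc1OC | intermediate
37 | syn aldol adduct of 33 with 35 (outer unit (2R,3S) in the acyl chain, imide still attached) | COc1cc([C@H](O)[C@H](C(=O)N4[C@H](Cc5ccccc5)COC4=O)Oc2c(OC)cc([C@@H](OC(=O)c9ccccc9)[C@H](CO[Si](C)(C)C(C)(C)C)Oc3c(OC)cc([C@@H]6Oc7c(OC)cc(C(=O)OC)cc7[C@H]6CO[Si](C)(C)C(C)(C)C)cc3OC)cc2OC)ccc1O[Si](C(C)C)(C(C)C)C(C)C | intermediate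
38 | outer threo (7S,8S) 1,3-diol, inner unit erythro benzoate | COc1cc([C@H](O)[C@H](CO)Oc2c(OC)cc([C@@H](OC(=O)c9ccccc9)[C@H](CO[Si](C)(C)C(C)(C)C)Oc3c(OC)cc([C@@H]6Oc7c(OC)cc(C(=O)OC)cc7[C@H]6CO[Si](C)(C)C(C)(C)C)cc3OC)cc2OC)ccc1O[Si](C(C)C)(C(C)C)C(C)C | intermediate
39 | outer C9 mono-TBS ether of 38 (outer C7–OH free, threo) | COc1cc([C@H](O)[C@H](CO[Si](C)(C)C(C)(C)C)Oc2c(OC)cc([C@@H](OC(=O)c9ccccc9)[C@H](CO[Si](C)(C)C(C)(C)C)Oc3c(OC)cc([C@@H]6Oc7c(OC)cc(C(=O)OC)cc7[C@H]6CO[Si](C)(C)C(C)(C)C)cc3OC)cc2OC)ccc1O[Si](C(C)C)(C(C)C)C(C)C | intermediate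
40 | bis-benzoate, both units erythro (7R,8S), C5 methyl ester | COc1cc([C@@H](OC(=O)c8ccccc8)[C@H](CO[Si](C)(C)C(C)(C)C)Oc2c(OC)cc([C@@H](OC(=O)c9ccccc9)[C@H](CO[Si](C)(C)C(C)(C)C)Oc3c(OC)cc([C@@H]6Oc7c(OC)cc(C(=O)OC)cc7[C@H]6CO[Si](C)(C)C(C)(C)C)cc3OC)cc2OC)ccc1O[Si](C(C)C)(C(C)C)C(C)C | intermediate
41 | triol: C5–CH2OH and both C7–OH free; three CH2OTBS and the aryl triisopropylsilyl ether retained | COc1cc([C@@H](O)[C@H](CO[Si](C)(C)C(C)(C)C)Oc2c(OC)cc([C@@H](O)[C@H](CO[Si](C)(C)C(C)(C)C)Oc3c(OC)cc([C@@H]6Oc7c(OC)cc(CO)cc7[C@H]6CO[Si](C)(C)C(C)(C)C)cc3OC)cc2OC)ccc1O[Si](C(C)C)(C(C)C)C(C)C | intermediate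
42 | C5 aldehyde of 41 | COc1cc([C@@H](O)[C@H](CO[Si](C)(C)C(C)(C)C)Oc2c(OC)cc([C@@H](O)[C@H](CO[Si](C)(C)C(C)(C)C)Oc3c(OC)cc([C@@H]6Oc7c(OC)cc(C=O)cc7[C@H]6CO[Si](C)(C)C(C)(C)C)cc3OC)cc2OC)ccc1O[Si](C(C)C)(C(C)C)C(C)C | intermediate
43 | C5 (E)-propenal, fourfold silyl-protected target | COc1cc([C@@H](O)[C@H](CO[Si](C)(C)C(C)(C)C)Oc2c(OC)cc([C@@H](O)[C@H](CO[Si](C)(C)C(C)(C)C)Oc3c(OC)cc([C@@H]6Oc7c(OC)cc(/C=C/C=O)cc7[C@H]6CO[Si](C)(C)C(C)(C)C)cc3OC)cc2OC)ccc1O[Si](C(C)C)(C(C)C)C(C)C | intermediate
44 | CNP0192639.1 | COc1cc([C@@H](O)[C@H](CO)Oc2c(OC)cc([C@@H](O)[C@H](CO)Oc3c(OC)cc([C@@H]4Oc5c(OC)cc(/C=C/C=O)cc5[C@H]4CO)cc3OC)cc2OC)ccc1O | target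

**Totals**

Total step count: 29. Longest linear sequence: 24 steps (1 to 44 through steps 1–3, 6–11, 13, 15–20 and 22–29).

**Steps most likely to fail**

Step 8 (Wolff contraction). The excited diazo ketone may lose N2 to a free carbene that undergoes 1,2-hydride shift from C2, aromatising to the flavone, or inserts into the O–H bond of methanol, instead of undergoing the aryl shift. The fallback forms the C2–C3 bond by intramolecular carbenoid C–H insertion and sets out from iodophenol 2 and aldehyde 26. NaBH4 reduction of 26 would give (4-benzyloxy-3,5-dimethoxyphenyl)methanol F1, and PBr3 would convert it into 4-benzyloxy-3,5-dimethoxybenzyl bromide F2. Alkylation of 2 with F2 (K2CO3, DMF) would give methyl 4-[(4-benzyloxy-3,5-dimethoxybenzyl)oxy]-3-iodo-5-methoxybenzoate F3. Palladium-catalysed coupling of F3 with the Reformatsky reagent BrZnCH2CO2Me (Pd2(dba)3, XPhos, THF) would give the arylacetate F4, and diazo transfer (4-acetamidobenzenesulfonyl azide, DBU, MeCN) the aryldiazoacetate F5. A chiral dirhodium tetracarboxylate, Rh2(S-PTTL)4 (dirhodium tetrakis[N-phthaloyl-(S)-tert-leucinate]) or its enantiomer, chosen for the 2R series, would then insert the carbenoid into the benzylic O–CH2 bond in toluene at low temperature. This gives the cis ester 16, where the route is rejoined; the NaOMe equilibration of step 8 leads on to 17.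

Step 7 (diazo transfer). The lithium enolate 12 or the enolised trifluoroacetyl ketone 13 may open by retro-oxa-Michael elimination of the phenoxide and reclose, eroding the configuration at C2, or the opened chalcone may be lost. The fallback avoids any enolate and any diazo compound: it sets out from flavanone 11 and comes back at 17, with no new compound. Oxidative ring contraction with PhI(OAc)2 and catalytic H2SO4 in HC(OMe)3 at rt should work as follows: trivalent iodine adds at C3 of the enol ether formed under acid, and aryl carbon C4a migrates from C4 to C3 as iodobenzene leaves. The resulting orthoester collapses to the trans methyl ester.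

Step 20 (Mitsunobu inversion; step 25 is the same reaction type). The benzylic oxyphosphonium ion on the electron-rich ring may ionise, which would give a mixture of erythro and threo benzoates, or it may eliminate. The fallback replaces the substitution by an oxidation–reduction pair, sets out from 32 and comes back at 33. Dess–Martin periodinane (CH2Cl2, rt) would give the α-aryloxy aryl ketone F6. Zn(BH4)2 (Et2O/CH2Cl2, −40 °C) would reduce it under chelation control, zinc bridging the carbonyl and the C8 aryloxy oxygen and hydride arriving from the side of the C8 hydrogen, to the erythro alcohol F7. Benzoylation (BzCl, pyridine, DMAP) would then give 33.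

Further compounds
F1 | step 8 | (4-benzyloxy-3,5-dimethoxyphenyl)methanol | COc1cc(CO)cc(OC)c1OCc1ccccc1
F2 | step 8 | 4-benzyloxy-3,5-dimethoxybenzyl bromide | COc1cc(CBr)cc(OC)c1OCc1ccccc1
F3 | step 8 | methyl 4-[(4-benzyloxy-3,5-dimethoxybenzyl)oxy]-3-iodo-5-methoxybenzoate | COC(=O)c1cc(I)c(OCc2cc(OC)c(OCc3ccccc3)c(OC)c2)c(OC)c1
F4 | step 8 | methyl 4-[(4-benzyloxy-3,5-dimethoxybenzyl)oxy]-3-methoxy-5-(2-methoxy-2-oxoethyl)benzoate | COC(=O)Cc1cc(C(=O)OC)cc(OC)c1OCc1cc(OC)c(OCc2ccccc2)c(OC)c1
F5 | step 8 | methyl 4-[(4-benzyloxy-3,5-dimethoxybenzyl)oxy]-3-(1-diazo-2-methoxy-2-oxoethyl)-5-methoxybenzoate | COC(=O)C(=[N+]=[N-])c1cc(C(=O)OC)cc(OC)c1OCc1cc(OC)c(OCc2ccccc2)c(OC)c1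
F0 | step 7 | none | none
F6 | step 20 | C7 ketone of 32 (α-aryloxy aryl ketone, C8 unchanged) | COc1cc(C(=O)[C@H](CO[Si](C)(C)C(C)(C)C)Oc2c(OC)cc([C@@H]6Oc7c(OC)cc(C(=O)OC)cc7[C@H]6CO[Si](C)(C)C(C)(C)C)cc2OC)cc(OC)c1OCC(=O)N4[C@H](Cc5ccccc5)COC4=O
F7 | step 20 | erythro (7R,8S) alcohol, C7 epimer of 32 | COc1cc([C@@H](O)[C@H](CO[Si](C)(C)C(C)(C)C)Oc2c(OC)cc([C@@H]6Oc7c(OC)cc(C(=O)OC)cc7[C@H]6CO[Si](C)(C)C(C)(C)C)cc2OC)cc(OC)c1OCC(=O)N4[C@H](Cc5ccccc5)COC4=O
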